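**Strategy.** Ring B is read as a hidden p-cresol: the C8 oxygen lies para to C5, which carries the C14 methyl, and the neighbouring trans C3-oxygen/C4-methyl pair is the footprint of a trans-epoxide. The whole plan therefore rests on breaking C4–C5. In one operation the methyl-bearing para carbon of a 2,6-dibromophenol attacks the far carbon of a tethered (2R,3R)-epoxide, which closes ring A, removes aromaticity, fixes C3, C4 and C5, and leaves the C8 dienone. The precursor is a p-cresol with both ortho positions brominated and a CH2CH2 link from C10 to the oxirane. Hydrogenation, C9 oxidation, C7 aldol, esterification and dehydration then finish the target.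

Key step: step 6

Remark on the chemistry: positions are given in eremophilane numbering (ring A = C1–C5 and C10, ring B = C5–C10, C14 on C5, C15 on C4, β = the face of C14). Acetone and the D-fructose-derived epoxidation ketone are taken as purchased reagents.

Step 1
Reactants: 1 3-bromo-4-methylphenol
Product: 2 (3-bromo-4-methylphenoxy)tri(propan-2-yl)silane
Conditions: i-Pr3SiCl, imidazole, DMF, 25 °C
Reagents that add atoms: chlorotri(propan-2-yl)silane, CC(C)[Si](Cl)(C(C)C)C(C)C
Why: Imidazole-mediated O-silylation of a phenol; the bulky silyl ether is chosen because it survives the organozinc coupling and the basic (pH about 10.5) epoxidation medium.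

Step 2
Reactants: 2 (3-bromo-4-methylphenoxy)tri(propan-2-yl)silane; 3 (E)-5-bromopent-2-ene
Product: 5 {4-methyl-3-[(E)-pent-3-en-1-yl]phenoxy}tri(propan-2-yl)silane, via (E)-pent-3-en-1-ylzinc bromide 4 (not isolated)
Conditions: 3, Zn dust, LiCl, THF, 40 °C; then 2, Pd(OAc)2 (2 mol%), SPhos (2-dicyclohexylphosphino-2′,6′-dimethoxybiphenyl, 4 mol%), THF, 25–50 °C
Reagents that add atoms: none
Why: Negishi coupling of a primary alkylzinc halide with an aryl bromide; zinc insertion leaves the (E)-alkene untouched and the biarylphosphine suppresses β-hydride elimination, so the C10–C1 bond forms without alkene migration.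

Step 3
Reactants: 5 {4-methyl-3-[(E)-pent-3-en-1-yl]phenoxy}tri(propan-2-yl)silane
Product: 6 (4-methyl-3-{2-[(2R,3R)-3-methyloxiran-2-yl]ethyl}phenoxy)tri(propan-2-yl)silane
Conditions: 1,2:4,5-di-O-isopropylidene-β-D-erythro-2,3-hexodiulo-2,6-pyranose (0.3 equiv), KHSO5 (as 2KHSO5·KHSO4·K2SO4), K2CO3, Bu4NHSO4 (cat.), MeCN–CH2(OMe)2–H2O, pH 10.5, 0 °C
Reagents that add atoms: potassium peroxymonosulfate, [K+].[O-]S(=O)(=O)OO
Why: Shi asymmetric epoxidation (chiral dioxirane, spiro transition state) of an (E)-1,2-dialkyl alkene; the D-fructose-derived ketone delivers oxygen to the face that gives the (2R,3R)-trans-oxirane, which sets C3 and C4.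

Step 4
Reactants: 6 (4-methyl-3-{2-[(2R,3R)-3-methyloxiran-2-yl]ethyl}phenoxy)tri(propan-2-yl)silane
Product: 7 4-methyl-3-{2-[(2R,3R)-3-methyloxiran-2-yl]ethyl}phenol
Conditions: Bu4NF, AcOH (1.1 equiv each), THF, 0 °C
Reagents that add atoms: none
Why: Fluoride cleavage of an aryl silyl ether, buffered with acetic acid so that neither a free phenoxide nor acid can open the oxirane.

Step 5
Reactants: 7 4-methyl-3-{2-[(2R,3R)-3-methyloxiran-2-yl]ethyl}phenol
Product: 8 2,6-dibromo-4-methyl-3-{2-[(2R,3R)-3-methyloxiran-2-yl]ethyl}phenol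
Conditions: N-bromosuccinimide (2.05 equiv), i-Pr2NH (0.1 equiv), CH2Cl2, −20 → 0 °C, dark
Reagents that add atoms: N-bromosuccinimide, O=C1CCC(=O)N1Br
Why: Amine-catalysed ortho-bromination of a para-substituted phenol (electrophilic aromatic substitution); the by-product is succinimide and not HBr, so the oxirane survives while both carbons ortho to OH (C7 and C9) are blocked.

Step 6
Reactants: 8 2,6-dibromo-4-methyl-3-{2-[(2R,3R)-3-methyloxiran-2-yl]ethyl}phenol
Product: 9 (4aS,5R,6R)-1,3-dibromo-6-hydroxy-4a,5-dimethyl-5,6,7,8-tetrahydronaphthalen-2(4aH)-one (eremophilane numbering: 7,9-dibromo-3α-hydroxy-4β,5β-dimethyl-6,9-dien-8-one)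
Conditions: K2CO3 (0.2 equiv), (CF3)2CHOH, 0.01 M, 25 °C
Reagents that add atoms: none
Why: Proposed new method: the two bromine atoms make the phenol (pKa about 7) more acidic than the solvent, so catalytic base keeps it as a phenoxide whose oxygen is hydrogen-bonded and shielded, while the same solvent activates the oxirane by hydrogen bonding; the para carbon C5 then attacks the distal oxirane carbon C4 opposite to the C4–O bond and the alkoxide is protonated by the solvent. The closest known reaction types are the intramolecular para-C-alkylation of phenoxides by sulfonates, which gives ring-fused 4a-alkylcyclohexadienones, and the 6-endo opening of trans-epoxides by tethered arenes in fluorinated alcohols. Ring A (C10, C1, C2, C3, C4, C5) closes in the 6-endo mode through a chair in which the C3 oxygen and the C4 methyl are equatorial. C4 is set by inversion at the oxirane carbon, C3 is carried over unchanged (so the (2R,3R)-oxirane gives 3R,4R), and C5 is set by that chair, which places C14 axial and therefore cis to C15. The step needs para over ortho attack, C- over O-alkylation and 6-endo over 5-exo opening: bromine blocks C9, O-alkylation would need a seven- or eight-membered ring, and attack of a ring carbon through its π face tolerates the six-membered but not the five-membered fused transition state.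

Step 7
Reactants: 9 (4aS,5R,6R)-1,3-dibromo-6-hydroxy-4a,5-dimethyl-5,6,7,8-tetrahydronaphthalen-2(4aH)-one
Product: 10 (4aS,5R,6R,8aR)-6-hydroxy-4a,5-dimethyloctahydronaphthalen-2(1H)-one (cis-fused, 10β-H)
Conditions: H2 (1 atm), Pd/C (10% Pd), Et3N (2.5 equiv), EtOAc, 25 °C
Reagents that add atoms: none
Why: Heterogeneous hydrogenation with concurrent hydrogenolysis of both vinylic C–Br bonds; as for related 4a-methyl octalenones with cis-4,5-dimethyl groups in basic medium, hydrogen should add to C10 on the face of the angular methyl, which sets the cis ring fusion.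

Step 8
Reactants: 10 (4aS,5R,6R,8aR)-6-hydroxy-4a,5-dimethyloctahydronaphthalen-2(1H)-one
Product: 11 (4aS,5R,6R,8aR)-2,6-bis[(tert-butyldimethylsilyl)oxy]-4a,5-dimethyl-3,4,4a,5,6,7,8,8a-octahydronaphthalene (3-O-silyl ether and C8 silyl enol ether with the C8=C9 double bond)
Conditions: t-BuMe2SiCl (3 equiv), NaI (3 equiv), Et3N (4 equiv), MeCN, 50 °C
Reagents that add atoms: tert-butyl(chloro)dimethylsilane, CC(C)(C)[Si](C)(C)Cl
Why: O-silylation plus enol silylation under equilibrating conditions (iodosilane made in situ); this ketone has the cis-fused 10-methyl-2-decalone pattern of 5β-3-keto steroids, which enolise toward the ring-fusion carbon, so the more stable enol ether should be the one toward C9.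

Step 9
Reactants: 11 (4aS,5R,6R,8aR)-2,6-bis[(tert-butyldimethylsilyl)oxy]-4a,5-dimethyl-3,4,4a,5,6,7,8,8a-octahydronaphthalene
Product: 13 (1R,4aR,5R,6R,8aS)-1,6-bis[(tert-butyldimethylsilyl)oxy]-4a,5-dimethyloctahydronaphthalen-2(1H)-one, via β-face silyloxy oxirane 12 (not isolated)
Conditions: 3-ClC6H4CO3H (1.1 equiv), NaHCO3, CH2Cl2, −20 → 0 °C
Reagents that add atoms: 3-chloroperoxybenzoic acid, OOC(=O)c1cccc(Cl)c1
Why: Rubottom oxidation: the peracid epoxidises the enol ether on the convex β face, anti to the axial C4–C5 bond, and the silyloxy oxirane opens with 1,4-silyl shift to the α-silyloxy ketone, so the C9 oxygen is β (equatorial).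

Step 10
Reactants: 13 (1R,4aR,5R,6R,8aS)-1,6-bis[(tert-butyldimethylsilyl)oxy]-4a,5-dimethyloctahydronaphthalen-2(1H)-one
Product: 15 (1R,3R,4aR,5R,6R,8aS)-1,6-bis[(tert-butyldimethylsilyl)oxy]-3-(2-hydroxypropan-2-yl)-4a,5-dimethyloctahydronaphthalen-2(1H)-one, via lithium C7 enolate 14 (not isolated)
Conditions: LiN(i-Pr)2 (1.1 equiv), THF, −78 °C; acetone (3 equiv), −78 °C; AcOH, −78 °C
Reagents that add atoms: acetone, CC(C)=O
Why: Kinetic deprotonation of the α-silyloxy ketone takes place at the C7 methylene, and the lithium enolate adds to acetone (aldol addition) on the β face, anti to axial C4, which gives the equatorial 7β side chain (H7 α), also the thermodynamically preferred epimer.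

Step 11
Reactants: 15 (1R,3R,4aR,5R,6R,8aS)-1,6-bis[(tert-butyldimethylsilyl)oxy]-3-(2-hydroxypropan-2-yl)-4a,5-dimethyloctahydronaphthalen-2(1H)-one
Product: 16 (1R,3R,4aR,5R,6R,8aS)-1,6-dihydroxy-3-(2-hydroxypropan-2-yl)-4a,5-dimethyloctahydronaphthalen-2(1H)-one
Conditions: aq. HF (48%), MeCN, 0 → 25 °C
Reagents that add atoms: none
Why: Acidic fluoride desilylation cleaves both secondary silyl ethers without the basic conditions that would promote retro-aldol cleavage of the β-hydroxy ketone.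

Step 12
Reactants: 16 (1R,3R,4aR,5R,6R,8aS)-1,6-dihydroxy-3-(2-hydroxypropan-2-yl)-4a,5-dimethyloctahydronaphthalen-2(1H)-one; 17 angelic acid [(Z)-2-methylbut-2-enoic acid]
Product: 19 (1R,3R,4aR,5R,6R,8aS)-3-(2-hydroxypropan-2-yl)-4a,5-dimethyl-2-oxodecahydronaphthalene-1,6-diyl bis[(Z)-2-methylbut-2-enoate], via angelic 2,4,6-trichlorobenzoic anhydride 18 (not isolated)
Conditions: 17 (3 equiv), 2,4,6-Cl3C6H2COCl (3 equiv), Et3N (3 equiv), toluene, 25 °C; then 16, toluene, 80 °C
Reagents that add atoms: angelic acid (second molecule of 17), C/C=C(/C)C(=O)O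
Why: Yamaguchi-type esterification through the mixed anhydride, run without a nucleophilic catalyst so that the (Z)-geometry of the angelate is kept; two molecules of 17 are consumed, one for each of the two secondary hydroxyls (C3 and C9), while the tertiary hydroxyl is not acylated.

Step 13
Reactants: 19 (1R,3R,4aR,5R,6R,8aS)-3-(2-hydroxypropan-2-yl)-4a,5-dimethyl-2-oxodecahydronaphthalene-1,6-diyl bis[(Z)-2-methylbut-2-enoate]
Product: 21 (1R,3R,4aR,5R,6R,8aS)-4a,5-dimethyl-2-oxo-3-(prop-1-en-2-yl)decahydronaphthalene-1,6-diyl bis[(Z)-2-methylbut-2-enoate] (CNP0174755.1), via tertiary chlorosulfite 20 (not isolated)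
Conditions: SOCl2 (1.5 equiv), pyridine, −20 → 0 °C
Reagents that add atoms: none
Why: Base-induced dehydration of a tertiary alcohol through its chlorosulfite; the axial H7 lies on the concave face under C4 and is hard to reach, so pyridine should remove a methyl hydrogen and give the isopropenyl rather than the conjugated isopropylidene compound, leaving C7 and C9 untouched.

**Compound list**

1 | 3-bromo-4-methylphenol | Cc1ccc(O)cc1Br | starting material
2 | (3-bromo-4-methylphenoxy)tri(propan-2-yl)silane | Cc1ccc(O[Si](C(C)C)(C(C)C)C(C)C)cc1Br | intermediate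
3 | (E)-5-bromopent-2-ene | C/C=C/CCBr | starting material
4 | (E)-pent-3-en-1-ylzinc bromide | C/C=C/CC[Zn]Br | intermediate
5 | {4-methyl-3-[(E)-pent-3-en-1-yl]phenoxy}tri(propan-2-yl)silane | C/C=C/CCc1cc(O[Si](C(C)C)(C(C)C)C(C)C)ccc1C | intermediate
6 | (4-methyl-3-{2-[(2R,3R)-3-methyloxiran-2-yl]ethyl}phenoxy)tri(propan-2-yl)silane | C[C@H]1O[C@@H]1CCc1cc(O[Si](C(C)C)(C(C)C)C(C)C)ccc1C | intermediate
7 | 4-methyl-3-{2-[(2R,3R)-3-methyloxiran-2-yl]ethyl}phenol | C[C@H]1O[C@@H]1CCc1cc(O)ccc1C | intermediate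
8 | 2,6-dibromo-4-methyl-3-{2-[(2R,3R)-3-methyloxiran-2-yl]ethyl}phenol | C[C@H]1O[C@@H]1CCc1c(C)cc(Br)c(O)c1Br | intermediate
9 | (4aS,5R,6R)-1,3-dibromo-6-hydroxy-4a,5-dimethyl-5,6,7,8-tetrahydronaphthalen-2(4aH)-one | C[C@H]1[C@H](O)CCC2=C(Br)C(=O)C(Br)=C[C@]12C | intermediate
10 | (4aS,5R,6R,8aR)-6-hydroxy-4a,5-dimethyloctahydronaphthalen-2(1H)-one | C1C[C@@]2(C)[C@H](CC[C@@H](O)[C@@H]2C)CC1=O | intermediate
11 | (4aS,5R,6R,8aR)-2,6-bis[(tert-butyldimethylsilyl)oxy]-4a,5-dimethyl-3,4,4a,5,6,7,8,8a-octahydronaphthalene | C1C[C@@]2(C)[C@H](CC[C@@H](O[Si](C)(C)C(C)(C)C)[C@@H]2C)C=C1O[Si](C)(C)C(C)(C)C | intermediate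
12 | 8β,9β-oxirane of 11 (silyloxy oxirane, oxygen on the face of H10) | C1C[C@@]2(C)[C@H](CC[C@@H](O[Si](C)(C)C(C)(C)C)[C@@H]2C)[C@H]3O[C@@]13O[Si](C)(C)C(C)(C)C | intermediate
13 | (1R,4aR,5R,6R,8aS)-1,6-bis[(tert-butyldimethylsilyl)oxy]-4a,5-dimethyloctahydronaphthalen-2(1H)-one | C1C[C@@]2(C)[C@H](CC[C@@H](O[Si](C)(C)C(C)(C)C)[C@@H]2C)[C@@H](O[Si](C)(C)C(C)(C)C)C1=O | intermediate
14 | lithium enolate of 13 (C7=C8 double bond, O–Li on C8) | [Li]OC1=CC[C@@]2(C)[C@H](CC[C@@H](O[Si](C)(C)C(C)(C)C)[C@@H]2C)[C@H]1O[Si](C)(C)C(C)(C)C | intermediate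
15 | (1R,3R,4aR,5R,6R,8aS)-1,6-bis[(tert-butyldimethylsilyl)oxy]-3-(2-hydroxypropan-2-yl)-4a,5-dimethyloctahydronaphthalen-2(1H)-one | CC(C)(O)[C@H]1C[C@@]2(C)[C@H](CC[C@@H](O[Si](C)(C)C(C)(C)C)[C@@H]2C)[C@@H](O[Si](C)(C)C(C)(C)C)C1=O | intermediate
16 | (1R,3R,4aR,5R,6R,8aS)-1,6-dihydroxy-3-(2-hydroxypropan-2-yl)-4a,5-dimethyloctahydronaphthalen-2(1H)-one | CC(C)(O)[C@H]1C[C@@]2(C)[C@H](CC[C@@H](O)[C@@H]2C)[C@@H](O)C1=O | intermediate
17 | angelic acid, (Z)-2-methylbut-2-enoic acid | C/C=C(/C)C(=O)O | starting material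
18 | (Z)-2-methylbut-2-enoic 2,4,6-trichlorobenzoic anhydride | C/C=C(/C)C(=O)OC(=O)c1c(Cl)cc(Cl)cc1Cl | intermediate
19 | (1R,3R,4aR,5R,6R,8aS)-3-(2-hydroxypropan-2-yl)-4a,5-dimethyl-2-oxodecahydronaphthalene-1,6-diyl bis[(Z)-2-methylbut-2-enoate] | CC(C)(O)[C@H]1C[C@@]2(C)[C@H](CC[C@@H](OC(=O)/C(C)=C\C)[C@@H]2C)[C@@H](OC(=O)/C(C)=C\C)C1=O | intermediate
20 | chlorosulfite of the tertiary alcohol of 19 | CC(C)(OS(=O)Cl)[C@H]1C[C@@]2(C)[C@H](CC[C@@H](OC(=O)/C(C)=C\C)[C@@H]2C)[C@@H](OC(=O)/C(C)=C\C)C1=O | intermediate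
21 | (1R,3R,4aR,5R,6R,8aS)-4a,5-dimethyl-2-oxo-3-(prop-1-en-2-yl)decahydronaphthalene-1,6-diyl bis[(Z)-2-methylbut-2-enoate]; eremophilane numbering 3R,4R,5R,7R,9R,10S | C=C(C)[C@H]1C[C@@]2(C)[C@H](CC[C@@H](OC(=O)/C(C)=C\C)[C@@H]2C)[C@@H](OC(=O)/C(C)=C\C)C1=O | target

Total step count: 13. Longest linear sequence: 13 steps (1 → 21); compounds 3 and 17 enter as side inputs.

**Steps most likely to fail**

1. Step 6 (proposed new method). The phenoxide may be too weak a carbon nucleophile, the oxirane may be opened by the solvent or rearrange to a ketone, or attack may occur at the brominated ortho carbon or at the proximal oxirane carbon. The fallback forms the same C4–C5 bond by the known base-mediated para-C-alkylation of a phenoxide with a sulfonate; it sets out from 2 and comes back at 10. Asymmetric γ-alkoxyallylboration of acetaldehyde with the (Z)-γ-(methoxymethoxy)allyl diisopinocampheylborane antipode that gives the syn adduct provides (2R,3R)-3-(methoxymethoxy)pent-4-en-2-ol F1, in which the future C3 and C4 oxygens are already differentiated. Hydroboration with 9-borabicyclo[3.3.1]nonane (2.2 equiv) gives the C,O-bis(boryl) adduct F2 (not isolated), which is coupled with 2 (PdCl2(dppf), K3PO4, DMF–THF–H2O, 60 °C; B-alkyl Suzuki–Miyaura coupling) to give (2R,3R)-3-(methoxymethoxy)-5-{2-methyl-5-[tri(propan-2-yl)silyloxy]phenyl}pentan-2-ol F3. Mesylation (MeSO2Cl, Et3N) gives the methanesulfonate F4, buffered Bu4NF frees the phenol (2R,3R)-5-(5-hydroxy-2-methylphenyl)-3-(methoxymethoxy)pentan-2-yl methanesulfonate F5, and N-bromosuccinimide as in step 5 gives the dibromophenol (2R,3R)-5-(2,4-dibromo-3-hydroxy-6-methylphenyl)-3-(methoxymethoxy)pentan-2-yl methanesulfonate F6. KOC(CH3)3 in tert-butanol then closes ring A by attack of the para carbon on the only electrophilic carbon, C4, with inversion and through the same chair, to give (4aS,5R,6R)-1,3-dibromo-6-(methoxymethoxy)-4a,5-dimethyl-5,6,7,8-tetrahydronaphthalen-2(4aH)-one F7. Hydrogenation as in step 7 gives (4aS,5R,6R,8aR)-6-(methoxymethoxy)-4a,5-dimethyloctahydronaphthalen-2(1H)-one F8, and HCl in methanol removes the methoxymethyl group to give 10.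

2. Step 8. Enolisation may not discriminate well enough between C9 and C7, so that oxygen would later be placed at C7. The fallback reverses the order and uses kinetic control twice; it sets out from 10 and comes back at 16. Silylation of O3 (t-BuMe2SiCl, imidazole) gives (4aS,5R,6R,8aR)-6-[(tert-butyldimethylsilyl)oxy]-4a,5-dimethyloctahydronaphthalen-2(1H)-one F9. LiN(i-Pr)2 at −78 °C removes the more accessible C7 hydrogen to give the lithium C7 enolate F10 (not isolated), which adds to acetone on the β face to give the 7β aldol (3R,4aS,5R,6R,8aR)-6-[(tert-butyldimethylsilyl)oxy]-3-(2-hydroxypropan-2-yl)-4a,5-dimethyloctahydronaphthalen-2(1H)-one F11. The tertiary hydroxyl is capped (Et3SiOSO2CF3, 2,6-lutidine) to give the triethylsilyl ether F12. A second kinetic deprotonation now takes place at the C9 methylene rather than at the substituted C7, giving the lithium C9 enolate F13 (not isolated), which is oxidised with 2-(phenylsulfonyl)-3-phenyloxaziridine on the β face to the 9β-hydroxy ketone F14. Aqueous HF in MeCN removes both silyl groups to give 16.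

3. Step 13. Elimination may take the C7 hydrogen instead of a methyl hydrogen and give the conjugated isopropylidene ketone, or the β,γ-unsaturated ketone may isomerise afterwards. The fallback is a regiospecific Peterson olefination; it sets out from 13 and comes back at 21. Enolate 14, generated as in step 10, is added at −78 °C to 1-(trimethylsilyl)propan-2-one to give the β-hydroxysilane (1R,3R,4aR,5R,6R,8aS)-1,6-bis[(tert-butyldimethylsilyl)oxy]-3-[2-hydroxy-1-(trimethylsilyl)propan-2-yl]-4a,5-dimethyloctahydronaphthalen-2(1H)-one F15 (mixture at C11). Aqueous HF in MeCN removes both silyl ethers and induces the acid-type Peterson elimination, which can only form the C11=CH2 double bond, giving (1R,3R,4aR,5R,6R,8aS)-1,6-dihydroxy-4a,5-dimethyl-3-(prop-1-en-2-yl)octahydronaphthalen-2(1H)-one F16. Bis-angeloylation of F16 with 18 under the conditions of step 12 gives 21.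

**Further compounds**

F1 | step 6 | (2R,3R)-3-(methoxymethoxy)pent-4-en-2-ol | C[C@@H](O)[C@H](OCOC)C=C
F2 | step 6 | C,O-bis(9-borabicyclo[3.3.1]nonan-9-yl) adduct of F1 (boron on the chain terminus and on the carbinol oxygen) | C[C@@H](OB1C2CCCC1CCC2)[C@H](OCOC)CCB1C2CCCC1CCC2
F3 | step 6 | (2R,3R)-3-(methoxymethoxy)-5-{2-methyl-5-[tri(propan-2-yl)silyloxy]phenyl}pentan-2-ol | C[C@@H](O)[C@H](OCOC)CCc1cc(O[Si](C(C)C)(C(C)C)C(C)C)ccc1C
F4 | step 6 | (2R,3R)-3-(methoxymethoxy)-5-{2-methyl-5-[tri(propan-2-yl)silyloxy]phenyl}pentan-2-yl methanesulfonate | C[C@@H](OS(C)(=O)=O)[C@H](OCOC)CCc1cc(O[Si](C(C)C)(C(C)C)C(C)C)ccc1C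
F5 | step 6 | (2R,3R)-5-(5-hydroxy-2-methylphenyl)-3-(methoxymethoxy)pentan-2-yl methanesulfonate | C[C@@H](OS(C)(=O)=O)[C@H](OCOC)CCc1cc(O)ccc1C
F6 | step 6 | (2R,3R)-5-(2,4-dibromo-3-hydroxy-6-methylphenyl)-3-(methoxymethoxy)pentan-2-yl methanesulfonate | C[C@@H](OS(C)(=O)=O)[C@H](OCOC)CCc1c(C)cc(Br)c(O)c1Br
F7 | step 6 | (4aS,5R,6R)-1,3-dibromo-6-(methoxymethoxy)-4a,5-dimethyl-5,6,7,8-tetrahydronaphthalen-2(4aH)-one | C[C@H]1[C@H](OCOC)CCC2=C(Br)C(=O)C(Br)=C[C@]12C
F8 | step 6 | (4aS,5R,6R,8aR)-6-(methoxymethoxy)-4a,5-dimethyloctahydronaphthalen-2(1H)-one | C1C[C@@]2(C)[C@H](CC[C@@H](OCOC)[C@@H]2C)CC1=O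
F9 | step 8 | (4aS,5R,6R,8aR)-6-[(tert-butyldimethylsilyl)oxy]-4a,5-dimethyloctahydronaphthalen-2(1H)-one | C1C[C@@]2(C)[C@H](CC[C@@H](O[Si](C)(C)C(C)(C)C)[C@@H]2C)CC1=O
F10 | step 8 | lithium enolate of F9 (C7=C8 double bond) | [Li]OC1=CC[C@@]2(C)[C@H](CC[C@@H](O[Si](C)(C)C(C)(C)C)[C@@H]2C)C1
F11 | step 8 | (3R,4aS,5R,6R,8aR)-6-[(tert-butyldimethylsilyl)oxy]-3-(2-hydroxypropan-2-yl)-4a,5-dimethyloctahydronaphthalen-2(1H)-one | CC(C)(O)[C@H]1C[C@@]2(C)[C@H](CC[C@@H](O[Si](C)(C)C(C)(C)C)[C@@H]2C)CC1=O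
F12 | step 8 | (3R,4aS,5R,6R,8aR)-6-[(tert-butyldimethylsilyl)oxy]-4a,5-dimethyl-3-{2-[(triethylsilyl)oxy]propan-2-yl}octahydronaphthalen-2(1H)-one | CC(C)(O[Si](CC)(CC)CC)[C@H]1C[C@@]2(C)[C@H](CC[C@@H](O[Si](C)(C)C(C)(C)C)[C@@H]2C)CC1=O
F13 | step 8 | lithium enolate of F12 (C8=C9 double bond) | CC(C)(O[Si](CC)(CC)CC)[C@H]1C[C@@]2(C)[C@H](CC[C@@H](O[Si](C)(C)C(C)(C)C)[C@@H]2C)C=C1O[Li]
F14 | step 8 | (1R,3R,4aR,5R,6R,8aS)-6-[(tert-butyldimethylsilyl)oxy]-1-hydroxy-4a,5-dimethyl-3-{2-[(triethylsilyl)oxy]propan-2-yl}octahydronaphthalen-2(1H)-one | CC(C)(O[Si](CC)(CC)CC)[C@H]1C[C@@]2(C)[C@H](CC[C@@H](O[Si](C)(C)C(C)(C)C)[C@@H]2C)[C@@H](O)C1=O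
F15 | step 13 | (1R,3R,4aR,5R,6R,8aS)-1,6-bis[(tert-butyldimethylsilyl)oxy]-3-[2-hydroxy-1-(trimethylsilyl)propan-2-yl]-4a,5-dimethyloctahydronaphthalen-2(1H)-one (C11 epimers) | C[Si](C)(C)CC(C)(O)[C@H]1C[C@@]2(C)[C@H](CC[C@@H](O[Si](C)(C)C(C)(C)C)[C@@H]2C)[C@@H](O[Si](C)(C)C(C)(C)C)C1=O
F16 | step 13 | (1R,3R,4aR,5R,6R,8aS)-1,6-dihydroxy-4a,5-dimethyl-3-(prop-1-en-2-yl)octahydronaphthalen-2(1H)-one | C=C(C)[C@H]1C[C@@]2(C)[C@H](CC[C@@H](O)[C@@H]2C)[C@@H](O)C1=O
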